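# Proposed synthesis of CNP0309781.1 by a three-component Michael–alkylation on 2-methylcyclohexenone

Compound numbers are those of the steps and of the compound list. Bicyclic compounds are named with the locants of the target: ring B is C1, C2, C3, C3a, C7a and ring A is C3a, C4, C5, C6, C7, C7a.

## Analysis of the target

The target (C20H33BrO) is a trans-fused hydrindane: cyclopentane ring B is fused to cyclohexane ring A, and C1 carries an (E)-2,6-dimethylhepta-1,5-dienyl chain. Its five stereocentres are contiguous and have the configuration (1S,3aS,4S,7R,7aS). C3a is quaternary with a β methyl group and C7a carries an α hydrogen, so the fusion is trans. The bromine at C4 is equatorial and cis to the angular methyl group. The hydroxyl at C7 is axial and 1,3-diaxial to that methyl group. The C1 chain lies on the α face, trans to C7 and to the angular methyl group. The sensitive groups are a secondary bromide on a neopentyl carbon (not accessible by substitution, prone to reduction), a tertiary alcohol (dehydration, lactonisation with any carboxyl group at C1) and two trisubstituted alkenes, one of which must be E. The difficulties are the quaternary centre flanked by stereocentres, a trans ring fusion that becomes epimerisable once C7 is a ketone, and the 1,4-relationship of the heteroatoms at C4 and C7. The strategy rests on one feature: C3a and C7a are adjacent ring A carbons that hold the two ends of ring B trans, and C4 is a ketone-equivalent position. C3a, C7a and C4 therefore map onto the α-carbon, β-carbon and carbonyl carbon of 2-methylcyclohexenone 3.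

## Retrosynthetic reasoning

**C7–CH3 (30 from 29).** The methyl group is removed last. A ketone at C7 in the rigid bicycle has its β face blocked by the 1,3-diaxial angular methyl group, so a methyl nucleophile should enter equatorially from the α face and give the axial hydroxyl. Forming the tertiary alcohol after all ester chemistry also avoids γ-lactone formation between C7–OH and a C1 carboxyl group.

**C7 oxidation level (29 from 27 through 28).** The ketone is epimerisable at C7a, so C7 is carried as a silyl ether through the side-chain work and oxidised only immediately before the methyl addition.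

**Side chain (27 from 23 and 25, 23 from 22, 22 from 20).** Both C–C bonds at the distal alkene carbon are cut. A 1,1-dibromoalkene 23 lets the chain of 25 be introduced trans to C1 first and the methyl group second, each with defined geometry, which a direct olefination with a branched ylide or sulfone would not guarantee. Dibromoalkene 23 is the one-carbon homologue of aldehyde 22, which comes from ester 20.

**C4–H (20 from 19).** The bromide stereocentre is made by adding hydrogen to a vinyl bromide, not by forming the C–Br bond on a saturated carbon. The hydrogen atom should arrive from the α face, opposite the angular methyl group, leaving bromine equatorial. This has to precede the side chain, whose alkenes would also be reduced.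

**C4–Br (19 from 18, 18 from 16).** The vinyl bromide comes from the enol triflate. The triflate comes regiospecifically from the enolate released by conjugate reduction of enone 16.

**C7–O (16 from 15, 15 from 13).** The enone has no α′ hydrogen because C3a is quaternary. It can therefore enolise only through C7, and oxidation of the resulting dienol ether places oxygen at C7. The enone thus serves twice: for the remote oxidation and for the enolate that leads to the bromide.

**C1–C2 and ring B (13 from 12, 12 from 11).** Ring B is closed by alkylation of the ester enolate with a primary iodide, a 5-exo closure made possible by the trans arrangement of the two arms. The ketone, which is more acidic than the ester, is masked as the enol silane in 11, and the same enol silane is then the substrate for dehydrogenation to 13.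

**Two-carbon arm (11 from 10, 9, 8 and 7).** The allyl group of 7 is shortened by one carbon and turned into the iodide.

**C7a–C1 and C3a–C3 (7 from 3, 2 and 4).** Both arms are attached to enone 3 in one operation. Conjugate addition of ketene acetal 2 forms C7a–C1 and fixes the enolate as enol silane 5; allylation of the derived enolate 6 with 4 forms C3a–C3. All risk is concentrated here, since the precursors are one step from purchased materials.

**Ketene acetal (2 from 1).** O-Silylation of the ester enolate.

## Alternatives that were turned down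

**Alternative 1: ring contraction of a bromo trans-decalin.**
- Disconnection: C1–C2 is formed by a 1,2-shift. Aldehyde A1 (4-bromo-7-hydroxy-3a,7-dimethyloctahydroindene-1-carbaldehyde) is traced back to the decalin hydroxy mesylate A2, in which ring B is six-membered.
- Forward key step: an alkoxide base deprotonates the secondary hydroxyl of A2, and the ring bond antiperiplanar to the equatorial mesylate migrates. The ring contracts and the carbinol carbon becomes the formyl group at C1.
- For: the shift is stereospecific. A1 already contains the complete ring A with bromide and tertiary alcohol, so only the olefination remains. On end-game brevity this alternative is clearly stronger than the chosen route.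
- Against: the whole difficulty moves into A2. A decalin with six stereocentres, including the equatorial neopentyl bromide and the tertiary alcohol, must exist before the key step, and nothing in the plan says how they are set. A1 is a γ-hydroxy aldehyde with an epimerisable C1; under the alkoxide it can epimerise and be trapped as a lactol with the C7 hydroxyl. The secondary bromide is also exposed to strong base.
- Comparison: the chosen strategy offers a key precursor available in one step, absolute configuration from a single catalytic event, and a C1 handle kept as a robust ester until the bromide is in place.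

**Alternative 2: angular methyl through a directed cyclopropane.**
- Disconnection: the C3a–CH3 bond. The methyl group is introduced as a methylene bridged across C3a and C7a in the cyclopropane-bridged carbinol A3, made from the allylic alcohol A4 (trans-4-silyloxy-2,3,4,5,6,7-hexahydro-1H-inden-7-ol).
- Forward key step: a zinc carbenoid, directed by the C7 hydroxyl, cyclopropanates the tetrasubstituted C3a=C7a alkene on the hydroxyl face. The C7a–CH2 bond is cleaved reductively later.
- For: hydroxyl-directed cyclopropanation is one of the most dependable ways to functionalise a tetrasubstituted alkene on one face. Both ring A oxygens are present from the start, whereas the chosen route spends three steps on oxidising C7; on this point the alternative is stronger.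
- Against: the C7a hydrogen appears only when the cyclopropane is opened through a C7 ketone. The ring fusion is then decided by protonation of an enolate, which tends toward the cis-hydrindanone. A3 has no functional group at C1, so the side chain cannot be attached without redesign. The C4 oxygen would have to be exchanged for bromine by substitution at a neopentyl carbon. A4 needs its own asymmetric step.
- Comparison: in the chosen route the trans relationship is set by a C–C bond formation anti to an existing substituent, and C1 is functionalised from the key step on.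

**Alternative 3: asymmetric Stetter reaction.**
- Disconnection: C3a–C4. Ring A is closed by intramolecular conjugate addition of an acyl anion equivalent, taking the dione A5 ((3aS,7aS)-3a-methylhexahydroindene-4,7-dione) back to the keto aldehyde A6.
- Forward key step: a chiral triazolium-derived carbene with a silylamide base converts the aldehyde carbon of A6 into a nucleophile that adds to the methyl-bearing β-carbon of the cyclopentenyl ketone.
- For: the quaternary centre and ring A form in one catalytic enantioselective step from an achiral substrate, with both ring A carbonyls in place. On step count to a 4,7-dioxygenated hydrindane this is stronger than the chosen route.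
- Against: the acceptor carbon is fully substituted and part of a cyclopentene, which is at the limit of this reaction. The aldehyde of A6 is enolisable under the base. The fusion hydrogen again comes from protonation α to a ketone, and A5 can drift to the cis isomer. The two ketones must be differentiated, and C1 is a bare methylene.
- Comparison: the chosen strategy is longer to the bicycle but sets both ring B arms and the C1 handle in the key step, and it never relies on protonation to set the ring fusion.

Key step: step 2

Assumption: the (S)-prolinol-derived oxazaborolidinium ion is taken to direct the ketene acetal to the Re face of the β-carbon of 3; if the sense of induction is the opposite, the (R)-catalyst is used and nothing else changes.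

## Route

Step 1
Reactants: 1 tert-butyl acetate
Product: 2 1-tert-butoxy-1-(trimethylsilyloxy)ethene
Conditions: LiN(i-Pr)2, THF, −78 °C; (CH3)3SiCl, −78 °C → rt; distillation
Reagents that add atoms: chlorotrimethylsilane, C[Si](C)(C)Cl
Why: Kinetic deprotonation of the ester and O-silylation of the lithium enolate (silyl ketene acetal formation); the tert-butyl group suppresses self-condensation.

Step 2
Reactants: 3 2-methylcyclohex-2-en-1-one; 2 1-tert-butoxy-1-(trimethylsilyloxy)ethene; 4 allyl bromide (3-bromoprop-1-ene)
Product: 7 tert-butyl 2-[(1S,2S)-2-methyl-3-oxo-2-(prop-2-en-1-yl)cyclohexyl]acetate, via enol silane 5 (not isolated), via lithium enolate 6 (not isolated)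
Conditions: (S)-3,3-diphenyl-1-(2-methylphenyl)tetrahydro-1H,3H-pyrrolo[1,2-c][1,3,2]oxazaborole·HN(SO2CF3)2 (10 mol %), Ph3P=O (15 mol %), toluene, −20 °C; solvent exchange to THF; CH3Li, 0 °C; then 4, DMPU, −78 → 0 °C
Reagents that add atoms: none
Why: Catalytic enantioselective Mukaiyama–Michael addition followed by alkylation of the regenerated enolate (conjugate addition–enolate trapping), a known sequence on 2-substituted cyclohexenones. The boron centre of the oxazaborolidinium ion binds the carbonyl oxygen of 3, ketene acetal 2 attacks the β-carbon, and the silyl group is relayed by Ph3P=O to the enolate oxygen, which frees the catalyst and stores the enolate regiospecifically as enol silane 5. CH3Li then cleaves the Si–O bond (giving tetramethylsilane) faster than it adds to the hindered tert-butyl ester, and the tetrasubstituted lithium enolate 6 is alkylated by 4 at the methyl-bearing carbon before it can equilibrate. Two C–C bonds form and no ring is closed. The CH stereocentre (S) is set by the catalyst, which must expose the Re face of the β-carbon of the bound enone. The quaternary centre (S) is set by the substrate: allylic 1,2-strain with the enolate methyl group turns the acetate arm pseudoaxial and the allyl halide enters along the axial trajectory on the opposite face, so that allyl and acetate arms end up trans. The step needs 1,4- over 1,2-addition (soft silyl nucleophile, Lewis acid activation), C- over O-alkylation (lithium enolate, allylic bromide) and survival of the ester toward CH3Li and toward the enolate oxygen (bulk of the tert-butyl group).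

Step 3
Reactants: 7 tert-butyl 2-[(1S,2S)-2-methyl-3-oxo-2-(prop-2-en-1-yl)cyclohexyl]acetate
Product: 8 tert-butyl 2-[(1S,2S)-2-methyl-3-oxo-2-(2-oxoethyl)cyclohexyl]acetate
Conditions: O3, CH2Cl2, −78 °C; PPh3, −78 °C → rt
Reagents that add atoms: ozone, [O-][O+]=O
Why: Ozonolysis with reductive work-up; the terminal alkene is the only group that reacts with ozone, and the quaternary centre prevents epimerisation next to the ketone.

Step 4
Reactants: 8 tert-butyl 2-[(1S,2S)-2-methyl-3-oxo-2-(2-oxoethyl)cyclohexyl]acetate
Product: 9 tert-butyl 2-[(1S,2S)-2-(2-hydroxyethyl)-2-methyl-3-oxocyclohexyl]acetate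
Conditions: NaBH4, EtOH/CH2Cl2, −78 °C
Reagents that add atoms: none
Why: Chemoselective borohydride reduction; at −78 °C the unhindered aldehyde should react far faster than the ketone flanked by the quaternary carbon.

Step 5
Reactants: 9 tert-butyl 2-[(1S,2S)-2-(2-hydroxyethyl)-2-methyl-3-oxocyclohexyl]acetate
Product: 10 tert-butyl 2-[(1S,2S)-2-(2-iodoethyl)-2-methyl-3-oxocyclohexyl]acetate
Conditions: I2, PPh3, imidazole, CH2Cl2, 0 °C → rt
Reagents that add atoms: iodine, II
Why: Appel-type iodination of the primary alcohol by SN2 displacement of the alkoxyphosphonium group; the neutral conditions leave the γ-iodo ketone open-chain.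

Step 6
Reactants: 10 tert-butyl 2-[(1S,2S)-2-(2-iodoethyl)-2-methyl-3-oxocyclohexyl]acetate
Product: 11 tert-butyl 2-[(1S,2S)-3-[(tert-butyldimethylsilyl)oxy]-2-(2-iodoethyl)-2-methylcyclohex-3-en-1-yl]acetate
Conditions: t-BuMe2SiOTf, Et3N, CH2Cl2, −78 → 0 °C
Reagents that add atoms: tert-butyldimethylsilyl trifluoromethanesulfonate, CC(C)(C)[Si](C)(C)OS(=O)(=O)C(F)(F)F
Why: Soft enolisation and O-silylation; the ketone can enolise only toward its CH2 side, so one enol silane forms. It masks the ketone (more acidic than the ester and able to O-alkylate with the iodide) and is the substrate for step 8.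

Step 7
Reactants: 11 tert-butyl 2-[(1S,2S)-3-[(tert-butyldimethylsilyl)oxy]-2-(2-iodoethyl)-2-methylcyclohex-3-en-1-yl]acetate
Product: 12 tert-butyl (1R,3aS,7aS)-4-[(tert-butyldimethylsilyl)oxy]-3a-methyl-2,3,3a,6,7,7a-hexahydro-1H-indene-1-carboxylate
Conditions: LiN(i-Pr)2, THF, −78 °C; then DMPU, −78 → 0 °C
Reagents that add atoms: none
Why: Intramolecular alkylation of the ester enolate (5-exo-tet, enolate double bond outside the forming ring) forms C1–C2 and ring B, with the trans fusion fixed by the trans arms. The ester should take the α position, trans to C7 and to the angular methyl group, which is also the thermodynamically preferred one; any β epimer can be equilibrated at aldehyde 22.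

Step 8
Reactants: 12 tert-butyl (1R,3aS,7aS)-4-[(tert-butyldimethylsilyl)oxy]-3a-methyl-2,3,3a,6,7,7a-hexahydro-1H-indene-1-carboxylate
Product: 13 tert-butyl (1R,3aS,7aS)-3a-methyl-4-oxo-2,3,3a,4,7,7a-hexahydro-1H-indene-1-carboxylate
Conditions: Pd(OAc)2 (1.1 equiv), CH3CN, rt
Reagents that add atoms: none
Why: Saegusa–Ito oxidation: palladation of the enol silane at C5 and β-hydride elimination from C6; only the C5=C6 enone can form because C3a is quaternary.

Step 9
Reactants: 13 tert-butyl (1R,3aS,7aS)-3a-methyl-4-oxo-2,3,3a,4,7,7a-hexahydro-1H-indene-1-carboxylate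
Product: 15 tert-butyl (1R,3aS,7S,7aS)-7-hydroxy-3a-methyl-4-oxo-2,3,3a,4,7,7a-hexahydro-1H-indene-1-carboxylate, via dienol silyl ether 14 (not isolated)
Conditions: t-BuMe2SiOTf, Et3N, CH2Cl2, 0 °C; then dimethyldioxirane, acetone/CH2Cl2, −78 → −20 °C; aqueous citric acid, THF, rt
Reagents that add atoms: dimethyldioxirane, CC1(C)OO1
Why: Vinylogous Rubottom oxidation: with no α′ hydrogen the enone enolises through C7, and epoxidation of the distal C6=C7 bond of the dienol ether followed by opening gives the γ-hydroxy enone. Attack is expected on the α face, anti to the angular methyl group, but the C7 configuration is unimportant because C7 becomes a ketone in step 21.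

Step 10
Reactants: 15 tert-butyl (1R,3aS,7S,7aS)-7-hydroxy-3a-methyl-4-oxo-2,3,3a,4,7,7a-hexahydro-1H-indene-1-carboxylate
Product: 16 tert-butyl (1R,3aS,7S,7aS)-7-[(tert-butyldimethylsilyl)oxy]-3a-methyl-4-oxo-2,3,3a,4,7,7a-hexahydro-1H-indene-1-carboxylate
Conditions: t-BuMe2SiCl, imidazole, DMF, rt
Reagents that add atoms: tert-butyldimethylsilyl chloride, CC(C)(C)[Si](C)(C)Cl
Why: Silyl ether formation; the C7 oxygen has to be inert to hydride, triflating agent and organometallic reagents until step 20.

Step 11
Reactants: 16 tert-butyl (1R,3aS,7S,7aS)-7-[(tert-butyldimethylsilyl)oxy]-3a-methyl-4-oxo-2,3,3a,4,7,7a-hexahydro-1H-indene-1-carboxylate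
Product: 18 tert-butyl (1R,3aS,7S,7aS)-7-[(tert-butyldimethylsilyl)oxy]-3a-methyl-4-[(trifluoromethanesulfonyl)oxy]-2,3,3a,6,7,7a-hexahydro-1H-indene-1-carboxylate, via lithium enolate 17 (not isolated)
Conditions: LiBH(s-Bu)3, THF, −78 °C; then PhN(SO2CF3)2, −78 → 0 °C
Reagents that add atoms: N-phenylbis(trifluoromethanesulfonimide), O=S(=O)(N(c1ccccc1)S(=O)(=O)C(F)(F)F)C(F)(F)F
Why: Conjugate hydride reduction of a β-unsubstituted cyclohexenone (1,2-attack is hindered by the quaternary C3a) releases the C4=C5 enolate regiospecifically, and O-triflation traps it as the enol triflate.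

Step 12
Reactants: 18 tert-butyl (1R,3aS,7S,7aS)-7-[(tert-butyldimethylsilyl)oxy]-3a-methyl-4-[(trifluoromethanesulfonyl)oxy]-2,3,3a,6,7,7a-hexahydro-1H-indene-1-carboxylate
Product: 19 tert-butyl (1R,3aS,7S,7aS)-4-bromo-7-[(tert-butyldimethylsilyl)oxy]-3a-methyl-2,3,3a,6,7,7a-hexahydro-1H-indene-1-carboxylate
Conditions: Ni(OAc)2·4H2O (10 mol %), 1,5-cyclooctadiene (25 mol %), Zn (20 mol %), LiBr, DMA/THF, rt
Reagents that add atoms: lithium bromide, [Li+].[Br-]
Why: Nickel-catalysed halogen exchange of an enol triflate: oxidative addition of zerovalent nickel to the C–O bond, triflate–bromide exchange and C–Br reductive elimination. It puts bromine on C4 without any substitution at the neopentyl carbon.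

Step 13
Reactants: 19 tert-butyl (1R,3aS,7S,7aS)-4-bromo-7-[(tert-butyldimethylsilyl)oxy]-3a-methyl-2,3,3a,6,7,7a-hexahydro-1H-indene-1-carboxylate
Product: 20 tert-butyl (1R,3aS,4S,7S,7aS)-4-bromo-7-[(tert-butyldimethylsilyl)oxy]-3a-methyloctahydro-1H-indene-1-carboxylate
Conditions: Mn(dpm)3 (10 mol %; dpm = 2,2,6,6-tetramethylheptane-3,5-dionate), PhSiH3, t-BuOOH, i-PrOH, rt
Reagents that add atoms: none
Why: Hydrogen-atom-transfer hydrogenation of a haloalkene: the metal hydride gives H to C5, and the resulting α-bromo radical at C4 takes its hydrogen along the axial trajectory from the α face, opposite the angular methyl group, so bromine ends up equatorial (4S). The C–Br bond should survive because the radical sits on the bromine-bearing carbon and no metal surface is involved.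

Step 14
Reactants: 20 tert-butyl (1R,3aS,4S,7S,7aS)-4-bromo-7-[(tert-butyldimethylsilyl)oxy]-3a-methyloctahydro-1H-indene-1-carboxylate
Product: 21 [(1R,3aS,4S,7S,7aS)-4-bromo-7-[(tert-butyldimethylsilyl)oxy]-3a-methyloctahydro-1H-inden-1-yl]methanol
Conditions: i-Bu2AlH, CH2Cl2, −78 → 0 °C; aqueous potassium sodium tartrate
Reagents that add atoms: none
Why: Hydride reduction of the ester to the primary alcohol; the aluminium hydride does not touch the hindered secondary bromide or the silyl ether.

Step 15
Reactants: 21 [(1R,3aS,4S,7S,7aS)-4-bromo-7-[(tert-butyldimethylsilyl)oxy]-3a-methyloctahydro-1H-inden-1-yl]methanol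
Product: 22 (1R,3aS,4S,7S,7aS)-4-bromo-7-[(tert-butyldimethylsilyl)oxy]-3a-methyloctahydro-1H-indene-1-carbaldehyde
Conditions: Dess–Martin periodinane, CH2Cl2, 0 °C → rt
Reagents that add atoms: none
Why: Dess–Martin oxidation; the α-formyl configuration is the stable one, so any β epimer carried from step 7 can be converted by brief treatment with DBU before step 16.

Step 16
Reactants: 22 (1R,3aS,4S,7S,7aS)-4-bromo-7-[(tert-butyldimethylsilyl)oxy]-3a-methyloctahydro-1H-indene-1-carbaldehyde
Product: 23 {[(1R,3aS,4S,7S,7aS)-4-bromo-1-(2,2-dibromoethenyl)-3a-methyloctahydro-1H-inden-7-yl]oxy}(tert-butyl)dimethylsilane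
Conditions: CBr4, PPh3, Zn, CH2Cl2, rt; then 22, 0 °C → rt
Reagents that add atoms: carbon tetrabromide, BrC(Br)(Br)Br
Why: Corey–Fuchs dibromo-olefination (Wittig reaction of the dibromomethylene ylide); the zinc variant avoids free bromophosphonium salts.

Step 17
Reactants: 24 5-bromo-2-methylpent-2-ene
Product: 25 (4-methylpent-3-en-1-yl)zinc bromide
Conditions: Zn dust, LiCl, THF, 40 °C
Reagents that add atoms: zinc, [Zn]
Why: Direct insertion of activated zinc into a primary alkyl bromide; the homoallylic organozinc is stable and the alkene does not interfere.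

Step 18
Reactants: 23 {[(1R,3aS,4S,7S,7aS)-4-bromo-1-(2,2-dibromoethenyl)-3a-methyloctahydro-1H-inden-7-yl]oxy}(tert-butyl)dimethylsilane; 25 (4-methylpent-3-en-1-yl)zinc bromide
Product: 26 {[(1R,3aS,4S,7S,7aS)-4-bromo-1-[(1Z)-2-bromo-6-methylhepta-1,5-dien-1-yl]-3a-methyloctahydro-1H-inden-7-yl]oxy}(tert-butyl)dimethylsilane
Conditions: PdCl2(DPEphos) (5 mol %; DPEphos = bis[2-(diphenylphosphino)phenyl] ether), THF/DMF, 0 °C → rt
Reagents that add atoms: none
Why: Negishi coupling as the trans-selective mono-alkylation of a 1,1-dibromoalkene: palladium inserts into the C–Br bond trans to the bulky ring substituent, so the chain is placed trans to C1 and the cis bromine remains. The alkyl bromide at C4 is inert to this catalyst.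

Step 19
Reactants: 26 {[(1R,3aS,4S,7S,7aS)-4-bromo-1-[(1Z)-2-bromo-6-methylhepta-1,5-dien-1-yl]-3a-methyloctahydro-1H-inden-7-yl]oxy}(tert-butyl)dimethylsilane
Product: 27 {[(1S,3aS,4S,7S,7aS)-4-bromo-1-[(1E)-2,6-dimethylhepta-1,5-dien-1-yl]-3a-methyloctahydro-1H-inden-7-yl]oxy}(tert-butyl)dimethylsilane
Conditions: (CH3)2Zn, Pd(P(t-Bu)3)2 (5 mol %), THF, rt
Reagents that add atoms: dimethylzinc, C[Zn]C
Why: Second Negishi coupling with retention at the alkenyl carbon; methyl replaces the remaining bromine and the E trisubstituted alkene results. The descriptor at C1 changes to S only because the substituent priorities change.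

Step 20
Reactants: 27 {[(1S,3aS,4S,7S,7aS)-4-bromo-1-[(1E)-2,6-dimethylhepta-1,5-dien-1-yl]-3a-methyloctahydro-1H-inden-7-yl]oxy}(tert-butyl)dimethylsilane
Product: 28 (1S,3aS,4S,7S,7aS)-4-bromo-1-[(1E)-2,6-dimethylhepta-1,5-dien-1-yl]-3a-methyloctahydro-1H-inden-7-ol
Conditions: Bu4NF, THF, rt
Reagents that add atoms: none
Why: Fluoride desilylation; the equatorial bromide has no antiperiplanar hydrogen and should not eliminate.

Step 21
Reactants: 28 (1S,3aS,4S,7S,7aS)-4-bromo-1-[(1E)-2,6-dimethylhepta-1,5-dien-1-yl]-3a-methyloctahydro-1H-inden-7-ol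
Product: 29 (1S,3aS,4S,7aS)-4-bromo-1-[(1E)-2,6-dimethylhepta-1,5-dien-1-yl]-3a-methyloctahydro-7H-inden-7-one
Conditions: Dess–Martin periodinane, CH2Cl2, 0 °C
Reagents that add atoms: none
Why: Dess–Martin oxidation under near-neutral conditions, chosen so that the C7a hydrogen next to the new ketone is not exchanged and the trans fusion is kept; the ketone is used at once.

Step 22
Reactants: 29 (1S,3aS,4S,7aS)-4-bromo-1-[(1E)-2,6-dimethylhepta-1,5-dien-1-yl]-3a-methyloctahydro-7H-inden-7-one
Product: 30 (1S,3aS,4S,7R,7aS)-4-bromo-1-[(1E)-2,6-dimethylhepta-1,5-dien-1-yl]-3a,7-dimethyloctahydro-1H-inden-7-ol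
Conditions: CH3MgBr, THF, −78 → −20 °C; aqueous NH4Cl
Reagents that add atoms: methylmagnesium bromide, C[Mg]Br
Why: Grignard 1,2-addition; the axial approach on the β face is blocked by the 1,3-diaxial angular methyl group, so methyl should enter equatorially from the α face and give the axial β hydroxyl (7R). Low temperature limits enolisation toward C7a.

## Compound list

1 | tert-butyl acetate | CC(=O)OC(C)(C)C | starting material
2 | 1-tert-butoxy-1-(trimethylsilyloxy)ethene | C=C(OC(C)(C)C)O[Si](C)(C)C | intermediate
3 | 2-methylcyclohex-2-en-1-one | CC1=CCCCC1=O | starting material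
4 | allyl bromide (3-bromoprop-1-ene) | C=CCBr | starting material
5 | tert-butyl 2-[(1S)-2-methyl-3-(trimethylsilyloxy)cyclohex-2-en-1-yl]acetate | CC1=C(O[Si](C)(C)C)CCC[C@H]1CC(=O)OC(C)(C)C | intermediate
6 | lithium (3S)-3-(2-tert-butoxy-2-oxoethyl)-2-methylcyclohex-1-en-1-olate | CC1=C(O[Li])CCC[C@H]1CC(=O)OC(C)(C)C | intermediate
7 | tert-butyl 2-[(1S,2S)-2-methyl-3-oxo-2-(prop-2-en-1-yl)cyclohexyl]acetate | C=CC[C@]1(C)C(=O)CCC[C@H]1CC(=O)OC(C)(C)C | intermediate
8 | tert-butyl 2-[(1S,2S)-2-methyl-3-oxo-2-(2-oxoethyl)cyclohexyl]acetate | O=CC[C@]1(C)C(=O)CCC[C@H]1CC(=O)OC(C)(C)C | intermediate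
9 | tert-butyl 2-[(1S,2S)-2-(2-hydroxyethyl)-2-methyl-3-oxocyclohexyl]acetate | OCC[C@]1(C)C(=O)CCC[C@H]1CC(=O)OC(C)(C)C | intermediate
10 | tert-butyl 2-[(1S,2S)-2-(2-iodoethyl)-2-methyl-3-oxocyclohexyl]acetate | ICC[C@]1(C)C(=O)CCC[C@H]1CC(=O)OC(C)(C)C | intermediate
11 | tert-butyl 2-[(1S,2S)-3-[(tert-butyldimethylsilyl)oxy]-2-(2-iodoethyl)-2-methylcyclohex-3-en-1-yl]acetate | ICC[C@]1(C)C(O[Si](C)(C)C(C)(C)C)=CCC[C@H]1CC(=O)OC(C)(C)C | intermediate
12 | tert-butyl (1R,3aS,7aS)-4-[(tert-butyldimethylsilyl)oxy]-3a-methyl-2,3,3a,6,7,7a-hexahydro-1H-indene-1-carboxylate | CC(C)(C)OC(=O)[C@@H]1CC[C@]2(C)C(O[Si](C)(C)C(C)(C)C)=CCC[C@@H]12 | intermediate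
13 | tert-butyl (1R,3aS,7aS)-3a-methyl-4-oxo-2,3,3a,4,7,7a-hexahydro-1H-indene-1-carboxylate | CC(C)(C)OC(=O)[C@@H]1CC[C@]2(C)C(=O)C=CC[C@@H]12 | intermediate
14 | tert-butyl (1R,3aS,7aS)-4-[(tert-butyldimethylsilyl)oxy]-3a-methyl-2,3,3a,7a-tetrahydro-1H-indene-1-carboxylate | CC(C)(C)OC(=O)[C@@H]1CC[C@]2(C)C(O[Si](C)(C)C(C)(C)C)=CC=C[C@@H]12 | intermediate
15 | tert-butyl (1R,3aS,7S,7aS)-7-hydroxy-3a-methyl-4-oxo-2,3,3a,4,7,7a-hexahydro-1H-indene-1-carboxylate | CC(C)(C)OC(=O)[C@@H]1CC[C@]2(C)C(=O)C=C[C@H](O)[C@@H]12 | intermediate
16 | tert-butyl (1R,3aS,7S,7aS)-7-[(tert-butyldimethylsilyl)oxy]-3a-methyl-4-oxo-2,3,3a,4,7,7a-hexahydro-1H-indene-1-carboxylate | CC(C)(C)OC(=O)[C@@H]1CC[C@]2(C)C(=O)C=C[C@H](O[Si](C)(C)C(C)(C)C)[C@@H]12 | intermediate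
17 | lithium (1R,3aS,7S,7aS)-1-(tert-butoxycarbonyl)-7-[(tert-butyldimethylsilyl)oxy]-3a-methyl-2,3,3a,6,7,7a-hexahydro-1H-inden-4-olate | CC(C)(C)OC(=O)[C@@H]1CC[C@]2(C)C(O[Li])=CC[C@H](O[Si](C)(C)C(C)(C)C)[C@@H]12 | intermediate
18 | tert-butyl (1R,3aS,7S,7aS)-7-[(tert-butyldimethylsilyl)oxy]-3a-methyl-4-[(trifluoromethanesulfonyl)oxy]-2,3,3a,6,7,7a-hexahydro-1H-indene-1-carboxylate | CC(C)(C)OC(=O)[C@@H]1CC[C@]2(C)C(OS(=O)(=O)C(F)(F)F)=CC[C@H](O[Si](C)(C)C(C)(C)C)[C@@H]12 | intermediate
19 | tert-butyl (1R,3aS,7S,7aS)-4-bromo-7-[(tert-butyldimethylsilyl)oxy]-3a-methyl-2,3,3a,6,7,7a-hexahydro-1H-indene-1-carboxylate | CC(C)(C)OC(=O)[C@@H]1CC[C@]2(C)C(Br)=CC[C@H](O[Si](C)(C)C(C)(C)C)[C@@H]12 | intermediate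
20 | tert-butyl (1R,3aS,4S,7S,7aS)-4-bromo-7-[(tert-butyldimethylsilyl)oxy]-3a-methyloctahydro-1H-indene-1-carboxylate | CC(C)(C)OC(=O)[C@@H]1CC[C@]2(C)[C@@H](Br)CC[C@H](O[Si](C)(C)C(C)(C)C)[C@@H]12 | intermediate
21 | [(1R,3aS,4S,7S,7aS)-4-bromo-7-[(tert-butyldimethylsilyl)oxy]-3a-methyloctahydro-1H-inden-1-yl]methanol | OC[C@@H]1CC[C@]2(C)[C@@H](Br)CC[C@H](O[Si](C)(C)C(C)(C)C)[C@@H]12 | intermediate
22 | (1R,3aS,4S,7S,7aS)-4-bromo-7-[(tert-butyldimethylsilyl)oxy]-3a-methyloctahydro-1H-indene-1-carbaldehyde | O=C[C@@H]1CC[C@]2(C)[C@@H](Br)CC[C@H](O[Si](C)(C)C(C)(C)C)[C@@H]12 | intermediate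
23 | {[(1R,3aS,4S,7S,7aS)-4-bromo-1-(2,2-dibromoethenyl)-3a-methyloctahydro-1H-inden-7-yl]oxy}(tert-butyl)dimethylsilane | BrC(Br)=C[C@@H]1CC[C@]2(C)[C@@H](Br)CC[C@H](O[Si](C)(C)C(C)(C)C)[C@@H]12 | intermediate
24 | 5-bromo-2-methylpent-2-ene | CC(C)=CCCBr | starting material
25 | (4-methylpent-3-en-1-yl)zinc bromide | CC(C)=CCC[Zn]Br | intermediate
26 | {[(1R,3aS,4S,7S,7aS)-4-bromo-1-[(1Z)-2-bromo-6-methylhepta-1,5-dien-1-yl]-3a-methyloctahydro-1H-inden-7-yl]oxy}(tert-butyl)dimethylsilane | CC(C)=CCC/C(Br)=C/[C@@H]1CC[C@]2(C)[C@@H](Br)CC[C@H](O[Si](C)(C)C(C)(C)C)[C@@H]12 | intermediate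
27 | {[(1S,3aS,4S,7S,7aS)-4-bromo-1-[(1E)-2,6-dimethylhepta-1,5-dien-1-yl]-3a-methyloctahydro-1H-inden-7-yl]oxy}(tert-butyl)dimethylsilane | CC(C)=CCC/C(C)=C/[C@@H]1CC[C@]2(C)[C@@H](Br)CC[C@H](O[Si](C)(C)C(C)(C)C)[C@@H]12 | intermediate
28 | (1S,3aS,4S,7S,7aS)-4-bromo-1-[(1E)-2,6-dimethylhepta-1,5-dien-1-yl]-3a-methyloctahydro-1H-inden-7-ol | CC(C)=CCC/C(C)=C/[C@@H]1CC[C@]2(C)[C@@H](Br)CC[C@H](O)[C@@H]12 | intermediate
29 | (1S,3aS,4S,7aS)-4-bromo-1-[(1E)-2,6-dimethylhepta-1,5-dien-1-yl]-3a-methyloctahydro-7H-inden-7-one | CC(C)=CCC/C(C)=C/[C@@H]1CC[C@]2(C)[C@@H](Br)CCC(=O)[C@@H]12 | intermediate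
30 | (1S,3aS,4S,7R,7aS)-4-bromo-1-[(1E)-2,6-dimethylhepta-1,5-dien-1-yl]-3a,7-dimethyloctahydro-1H-inden-7-ol | CC(C)=CCC/C(C)=C/[C@@H]1CC[C@]2(C)[C@@H](Br)CC[C@@](C)(O)[C@@H]12 | target

## Step count and least certain steps

Total: 22 steps. Longest linear sequence: 21 steps (steps 1–16 and 18–22, from 1); step 17 is a one-step branch.

**Step 2 (key step).**
- Risk: incomplete facial discrimination of the enone by the catalyst. The 2-methyl group removes the α-hydrogen contact that usually helps to organise a bound enone, and an acetate-derived ketene acetal has little steric bias. A second risk is competing addition of CH3Li to the ester during release of the enolate.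
- Fallback: it sets out from 7 of insufficient enantiomeric purity and returns at 7. Enantiocontrol is moved from the C–C bond formation to a catalyst-controlled ketone reduction. Catecholborane with the (S)-methyl CBS oxazaborolidine (toluene, −78 °C; the borane leaves the allyl group alone) should reduce both enantiomers of the ketone to the 3R carbinol. The wanted series gives tert-butyl 2-[(1S,2S,3R)-3-hydroxy-2-methyl-2-(prop-2-en-1-yl)cyclohexyl]acetate F1, and the contaminating mirror-image ketone gives the diastereomer tert-butyl 2-[(1R,2R,3R)-3-hydroxy-2-methyl-2-(prop-2-en-1-yl)cyclohexyl]acetate F2. The two differ in the cis/trans relation of hydroxyl and ring substituents and are separated by chromatography. Dess–Martin oxidation of F1 returns 7.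

**Step 9.**
- Risk: attack of the oxidant on the more electron-rich enol ether double bond (C4=C5) of 14, which would hydroxylate C5 instead of C7.
- Fallback: it sets out from 13 and returns at 15. The dienol ether 14 is formed as before and exposed to singlet oxygen (O2, tetraphenylporphyrin, light, CH2Cl2, −78 °C). The [4+2] cycloaddition places oxygen on both diene termini, expected on the α face, and gives the endoperoxide tert-butyl (1R,3aS,4S,7S,7aS)-4-[(tert-butyldimethylsilyl)oxy]-3a-methyl-4,7-epidioxy-2,3,3a,4,7,7a-hexahydro-1H-indene-1-carboxylate F3. Cleavage of the O–O bond with PPh3 lets the silyl hemiketal at C4 collapse to the ketone and leaves the C7 hydroxyl, giving 15.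

**Step 13.**
- Risk: poor facial selectivity in the hydrogen delivery to the C4 radical, or loss of bromine by over-reduction under the silane conditions.
- Fallback: it sets out from 19 and returns at 20. The radical pathway is replaced by surface-mediated syn addition of H2 (5 % Rh/Al2O3, ethyl acetate, rt). Both hydrogens should then come from the open α face, and rhodium is the catalyst least prone to cleave a vinylic C–Br bond. This fallback makes no new compound (F0).

**Step 18.**
- Risk: incomplete discrimination between the two C–Br bonds of the hindered dibromoalkene 23 (double alkylation, or coupling at the cis bromine), which would erode the alkene geometry.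
- Fallback: it sets out from 22 and returns at 27. The geometry is set by syn hydrometalation of an alkyne. Homologation of 22 with dimethyl (1-diazo-2-oxopropyl)phosphonate (K2CO3, CH3OH) gives the alkyne {[(1R,3aS,4S,7S,7aS)-4-bromo-1-ethynyl-3a-methyloctahydro-1H-inden-7-yl]oxy}(tert-butyl)dimethylsilane F4. Deprotonation with LiN(i-Pr)2 and methylation with CH3I gives the propynyl compound {[(1R,3aS,4S,7S,7aS)-4-bromo-3a-methyl-1-(prop-1-yn-1-yl)octahydro-1H-inden-7-yl]oxy}(tert-butyl)dimethylsilane F5. Hydrozirconation with Cp2Zr(H)Cl (excess, THF, equilibration places zirconium on the methyl-bearing carbon) and iodination give the vinyl iodide {[(1R,3aS,4S,7S,7aS)-4-bromo-1-[(1E)-2-iodoprop-1-en-1-yl]-3a-methyloctahydro-1H-inden-7-yl]oxy}(tert-butyl)dimethylsilane F6. Negishi coupling of F6 with 25 (Pd(PPh3)4, THF) proceeds with retention and gives 27.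

## Further compounds

F1 | step 2 | tert-butyl 2-[(1S,2S,3R)-3-hydroxy-2-methyl-2-(prop-2-en-1-yl)cyclohexyl]acetate | C=CC[C@]1(C)[C@H](O)CCC[C@H]1CC(=O)OC(C)(C)C
F2 | step 2 | tert-butyl 2-[(1R,2R,3R)-3-hydroxy-2-methyl-2-(prop-2-en-1-yl)cyclohexyl]acetate | C=CC[C@@]1(C)[C@H](O)CCC[C@@H]1CC(=O)OC(C)(C)C
F3 | step 9 | tert-butyl (1R,3aS,4S,7S,7aS)-4-[(tert-butyldimethylsilyl)oxy]-3a-methyl-4,7-epidioxy-2,3,3a,4,7,7a-hexahydro-1H-indene-1-carboxylate | CC(C)(C)OC(=O)[C@@H]1CC[C@]2(C)[C@@]3(O[Si](C)(C)C(C)(C)C)C=C[C@H](OO3)[C@@H]12
F0 | step 13 | none | none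
F4 | step 18 | {[(1R,3aS,4S,7S,7aS)-4-bromo-1-ethynyl-3a-methyloctahydro-1H-inden-7-yl]oxy}(tert-butyl)dimethylsilane | C#C[C@@H]1CC[C@]2(C)[C@@H](Br)CC[C@H](O[Si](C)(C)C(C)(C)C)[C@@H]12
F5 | step 18 | {[(1R,3aS,4S,7S,7aS)-4-bromo-3a-methyl-1-(prop-1-yn-1-yl)octahydro-1H-inden-7-yl]oxy}(tert-butyl)dimethylsilane | CC#C[C@@H]1CC[C@]2(C)[C@@H](Br)CC[C@H](O[Si](C)(C)C(C)(C)C)[C@@H]12
F6 | step 18 | {[(1R,3aS,4S,7S,7aS)-4-bromo-1-[(1E)-2-iodoprop-1-en-1-yl]-3a-methyloctahydro-1H-inden-7-yl]oxy}(tert-butyl)dimethylsilane | I/C(C)=C/[C@@H]1CC[C@]2(C)[C@@H](Br)CC[C@H](O[Si](C)(C)C(C)(C)C)[C@@H]12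
A1 | alternative 1 | (1R,3aS,4S,7R,7aS)-4-bromo-7-hydroxy-3a,7-dimethyloctahydro-1H-indene-1-carbaldehyde | O=C[C@@H]1CC[C@]2(C)[C@@H](Br)CC[C@@](C)(O)[C@@H]12
A2 | alternative 1 | 5-bromo-2,8-dihydroxy-4a,8-dimethyldecahydronaphthalen-1-yl methanesulfonate (trans-decalin, equatorial mesylate, axial cis hydroxyl) | CS(=O)(=O)O[C@@H]1[C@H](O)CC[C@]2(C)[C@@H](Br)CC[C@@](C)(O)[C@@H]12
A3 | alternative 2 | cyclopropane-bridged (C3a–CH2–C7a) 4-silyloxy bicyclic carbinol | O[C@@H]1CC[C@@H](O[Si](C)(C)C(C)(C)C)[C@]2(CCC3)C[C@]123
A4 | alternative 2 | trans-4-[(tert-butyldimethylsilyl)oxy]-2,3,4,5,6,7-hexahydro-1H-inden-7-ol | O[C@@H]1CC[C@@H](O[Si](C)(C)C(C)(C)C)C2=C1CCC2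
A5 | alternative 3 | (3aS,7aS)-3a-methylhexahydro-1H-indene-4,7-dione | C1CC[C@]2(C)C(=O)CCC(=O)[C@@H]12
A6 | alternative 3 | 4-(2-methylcyclopent-1-en-1-yl)-4-oxobutanal | CC1=C(CCC1)C(=O)CCC=O
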